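## Structural features

The target is 2-hydroxy-6-(13-hydroxy-2-oxotridecyl)-4-methoxybenzoic acid (C21H32O6), whose only ring is a benzene ring carrying CO2H at C1, a free phenol at C2, a methyl ether at C4 and an unbranched thirteen-carbon chain at C6, with hydrogen at C3 and C5. The chain has a ketone at C2' and a primary alcohol at C13', and there is no stereocentre, so the problem is one of regiochemistry and functional-group handling. The substituents at C6, C1 and C2 (chain, carboxyl, oxygen) are contiguous, and the two ring oxygens must end up differentiated: free at C2, methylated at C4. Several points are fragile: the 2-hydroxy-4-alkoxybenzoic acid decarboxylates in hot acid, and the carboxyl group and the C2' ketone close to a 3-alkylisocoumarin with loss of water. The C1' methylene is doubly activated, and the ketone and remote alcohol must be masked during ring construction. The key step uses the fact that C1, C2, C3 and C6, with ester, oxygen and chain attached, coincide with C5, C4, C3 and C6 of a 2-pyrone. The two missing atoms, C4 with its methoxyl and the unsubstituted C5, are the two carbons of 1,1-dimethoxyethene, and the O1–C2(=O) unit of the pyrone leaves as CO2. The ester at the future C1 activates the pyrone, fixes the regiochemistry, and later serves as the chelation handle for unmasking the C2 oxygen.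

## Logic of the disconnections

**20 to 18.** The carboxyl group is traced back to its methyl ester, so the decarboxylation-prone acid appears only in the last operation. The gain is a neutral, chromatographable precursor. The forward step must hydrolyse an ester that is flanked on both sides and deactivated by the ortho phenoxide. It is therefore routed through 19, formed by attack of the C1' enolate oxygen on the ester, and acidification must be cold.

**18 to 17.** Three masking bonds are cut together: O–CH3 at C2, the two C–O bonds of the dioxolane at C2', and O–Si at C13'. One Lewis-acidic operation plus aqueous acid removes all three. The gain is that 17 has no acidic hydrogen and no free ketone, which is what the ring-forming step needs. The demand is discrimination between the C2 and C4 methyl ethers, which rests on chelation to the neighbouring ester.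

**17 to 13 and 14.** The ring bonds C5–C6 and C3–C4 are cut, and the O1–C2(=O) bridge and one methoxyl are restored. The gain is large: the four-fold substitution pattern of the arene becomes a pyrone whose substituents are set by carbonyl chemistry. The forward step is a thermal cycloaddition on a diene deactivated by its 4-methoxyl and 6-alkyl groups, so it needs heat, excess 14 and rigorous exclusion of acid. The oxygen at pyrone C4 is kept as a methyl ether and not as an acyl group, because the alcohol released on aromatisation would cleave an enol ester and the freed acidic enol would destroy 14.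

**13 to 12.** The O–CH3 bond at pyrone O4 is cut. The acidic enol must be capped before 14 is introduced, and this oxygen becomes the C2 oxygen of the arene. The demand is alkylation at O4 and not at O2 or C3.

**12 to 11.** The lactone bond O1–C2 is cut, opening the pyrone to an acyclic tricarbonyl diester. Only one six-membered lactonisation is possible in 11. The demand is a base mild enough that C-cyclisation of the chain methylene onto the ester does not compete.

**11 to 8 and 9 (through 10).** The C–C bond between the ester-bearing carbon (future C1) and the acyl carbon (future C6) is cut. Symmetrical 9 then supplies C1, C2, C3, the ester and the lactone carbon in one piece. The demand is C- over O-acylation and activation of 8 without acid, since the dioxolane and the silyl ether are already present.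

**8 to 7 to 6.** The acid is traced to its methyl ester and the dioxolane to the ketone. The ketone must be masked before the chain is activated. Otherwise the beta-keto acid would decarboxylate and the later polycarbonyl array would have several cyclisation modes. The demand is ketalisation under aprotic conditions that keep the silyl ether.

**6 to 3 and 4 (through 5).** The C2–C3 bond of 6 (future C1'–C2') is cut. This two-carbon homologation turns a C12 acid into the C14 beta-keto ester. The demand is only that the acidic acyl intermediate is not held in hot alcohol longer than necessary.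

**3 to 1 (through 2).** The O–Si bond is cut. The remote alcohol must be capped for the acylations and for the cycloaddition, and the silyl group is chosen because the unmasking step from 17 to 18 removes it without an extra operation.

## Other disconnections considered

**Alternative 1:** The cut is the C6–C1' bond together with the lactone C–O bond. In the forward step, 2-hydroxy-4-methoxybenzoic acid A1 and the keto sulfoxonium ylide A2 are combined with [Cp*RhCl2]2 and NaOAc. Trivalent rhodium, directed by the carboxylate, metallates C6, the ylide carbon inserts with loss of its sulfoxide leaving group, and the resulting keto acid closes to isocoumarin A3. Silyl removal from A3 would give 19, and base would then give 20.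
- In favour: the arene is bought with the correct oxygen pattern, so no demethylation and no aromatisation are needed. C6 is the only C–H ortho to the carboxylate. A2 is two operations from 3. The ketone is born as the enol lactone and needs no protecting group.
- Against: the free ortho phenol can hold the metal in a salicylate-type chelate or direct it to C3, and the electron-rich acid may lose CO2 at the reaction temperature. If the phenol had to be masked as a methyl ether, the demethylation problem of the chosen plan would return.
- Comparison: on step economy (about five steps against ten) and on protecting-group count this alternative is better. On tolerance of the silyl ether it is equal. On predictability it is weaker, since it rests on a directing-group competition and a precious-metal catalyst, whereas the chosen plan risks only low reactivity.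

**Alternative 2:** The cut is the C1–C6 ring bond. In the forward step, Et3N in CH2Cl2 enolises the diketo-dioxinone A4. Dioxinone carbon C5 adds to the chain ketone, and dehydration gives the acetonide-protected resorcylate A5. Methylation of the free phenol, aqueous acid and then base would lead to 20.
- In favour: the conditions are mild and need no heat or pressure. The carboxyl group and the C2 oxygen arrive tied together, so the C4 hydroxyl is the only one free for methylation. The benzodioxinone opens directly to the acid, so no hindered ester has to be hydrolysed.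
- Against: A4 is a sensitive 1,3,5-tricarbonyl array carrying a further masked ketone. Its assembly from 8 needs several Claisen-type chain extensions. It can also close prematurely to a pyrone or fold the other way, and the dioxolane beta to the reacting ketone is exposed to base-induced elimination.
- Comparison: on oxygen differentiation and on mildness of the endgame this alternative is better. On step count it is equal at best. The chosen plan is stronger in that its polycarbonyl stage is locked as a stable pyrone before the ring-forming event, so the regiochemistry of ring closure is not a matter of folding.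

**Alternative 3:** The cuts are C2–C3, C4–C5 and C1–C2. In the forward step, Et3N dehydrochlorinates the glutaconyl chloride A6 to the vinylketene A7. Methoxyacetylene A8 adds by [2+2] cycloaddition to give cyclobutenone A9. Four-electron ring opening and six-electron ring closure then give the phenol ester A10. Aqueous acid would convert A10 into 18.
- In favour: the C2 phenol is delivered free and the C4 methyl ether is in place, so no BCl3 step is needed. The polarity of the alkyne fixes the regiochemistry.
- Against: A8 is a volatile, hazardous alkyne that is not routinely stocked. A6 has to be made by a separate multistep sequence that carries the ketal side chain at C3 and is prone to double-bond isomerisation. An acid chloride next to a dioxolane must survive Et3N, and ketenes generated this way dimerise readily.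
- Comparison: on oxygen differentiation this alternative is better than the chosen plan and equal to alternative 2. On mechanism it is more speculative for an ester-terminated vinylketene made by dehydrohalogenation. On step economy it is probably worse, because A6 is harder to reach than 13.

Key step: step 8

Remark on the chemistry: the target is taken as the open-chain keto acid and not as its cyclic lactol tautomer. All compounds are achiral except the transient bicyclic lactone 15, which is racemic. TBS = tert-butyldimethylsilyl throughout.

## Route

Step 1
Reactants: 1 12-hydroxydodecanoic acid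
Product: 3 12-[(tert-butyldimethylsilyl)oxy]dodecanoic acid, via silyl ester 2 (not isolated)
Conditions: TBSCl (2.3 equiv), imidazole, DMF, rt; then K2CO3, MeOH/THF/H2O, rt; 1 M HCl to pH 4–5, 0 °C
Reagents that add atoms: tert-butyldimethylsilyl chloride (TBSCl), CC(C)(C)[Si](C)(C)Cl
Why: Silylation of both hydroxyl and carboxyl groups, followed by selective hydrolysis of the much more labile silyl ester with aqueous carbonate, is the standard way to a silyloxy acid.

Step 2
Reactants: 3 12-[(tert-butyldimethylsilyl)oxy]dodecanoic acid; 4 Meldrum's acid (2,2-dimethyl-1,3-dioxane-4,6-dione)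
Product: 6 methyl 14-[(tert-butyldimethylsilyl)oxy]-3-oxotetradecanoate, via acyl Meldrum's acid 5 (not isolated)
Conditions: EDC·HCl, DMAP, CH2Cl2, 0 °C → rt; cold aq. KHSO4 wash; then MeOH (10 equiv), PhMe, 80 °C
Reagents that add atoms: methanol, CO
Why: Carbodiimide-mediated C-acylation of Meldrum's acid, then thermal methanolysis through the acylketene with loss of acetone and CO2, gives the beta-keto ester. Limiting the methanol and working in toluene keeps the primary silyl ether away from prolonged acidic alcoholysis.

Step 3
Reactants: 6 methyl 14-[(tert-butyldimethylsilyl)oxy]-3-oxotetradecanoate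
Product: 7 methyl 2-{2-[11-(TBSO)undecyl]-1,3-dioxolan-2-yl}acetate
Conditions: TMSOCH2CH2OTMS (2 equiv), TMSOTf (5 mol %), CH2Cl2, −78 → −20 °C; pyridine quench
Reagents that add atoms: 1,2-bis(trimethylsilyloxy)ethane, C[Si](C)(C)OCCO[Si](C)(C)C
Why: Silyl-transfer ketalisation (Noyori ketalisation) is aprotic and runs at low temperature, so the ketone is masked as the dioxolane without touching the silyl ether. Hexamethyldisiloxane is the only by-product.

Step 4
Reactants: 7 methyl 2-{2-[11-(TBSO)undecyl]-1,3-dioxolan-2-yl}acetate
Product: 8 2-{2-[11-(TBSO)undecyl]-1,3-dioxolan-2-yl}acetic acid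
Conditions: LiOH·H2O, THF/MeOH/H2O, rt; 1 M HCl to pH 4–5, 0 °C
Reagents that add atoms: LiOH (its hydroxide oxygen ends in the carboxyl group), [Li+].[OH-]
Why: Plain saponification; the dioxolane and silyl ether are stable to hydroxide, and the brief, cold, weakly acidic work-up spares both.

Step 5
Reactants: 8 2-{2-[11-(TBSO)undecyl]-1,3-dioxolan-2-yl}acetic acid; 9 dimethyl 3-oxopentanedioate (dimethyl 1,3-acetonedicarboxylate)
Product: 11 dimethyl 2-({2-[11-(TBSO)undecyl]-1,3-dioxolan-2-yl}acetyl)-3-oxopentanedioate, via acid chloride 10 (not isolated)
Conditions: Me2C=C(Cl)NMe2 (1.1 equiv), CH2Cl2, 0 °C → rt; then added to 9, MgCl2 (1.1 equiv), pyridine (2.2 equiv), CH2Cl2, 0 °C → rt; cold aq. citric acid work-up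
Reagents that add atoms: none
Why: The chloroenamine makes the acid chloride under neutral conditions with an amide as the only by-product, so no HCl reaches the dioxolane or silyl ether. Soft enolisation of 9 with MgCl2 and pyridine gives a chelated enolate that is acylated on carbon, the established C-acylation of 1,3-dicarbonyl compounds.

Step 6
Reactants: 11 dimethyl 2-({2-[11-(TBSO)undecyl]-1,3-dioxolan-2-yl}acetyl)-3-oxopentanedioate
Product: 12 methyl 4-hydroxy-2-oxo-6-({2-[11-(TBSO)undecyl]-1,3-dioxolan-2-yl}methyl)-2H-pyran-5-carboxylate
Conditions: DBU (1.2 equiv), PhMe, 80 °C; cold aq. citric acid work-up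
Reagents that add atoms: none
Why: The enolate oxygen of the newly introduced acyl ketone attacks the distal CH2CO2Me ester with loss of methanol, the known base-promoted lactonisation of 3,5-dioxo esters to 4-hydroxy-2-pyrones. No other six-membered lactone can form from 11.

Step 7
Reactants: 12 methyl 4-hydroxy-2-oxo-6-({2-[11-(TBSO)undecyl]-1,3-dioxolan-2-yl}methyl)-2H-pyran-5-carboxylate
Product: 13 methyl 4-methoxy-2-oxo-6-({2-[11-(TBSO)undecyl]-1,3-dioxolan-2-yl}methyl)-2H-pyran-5-carboxylate
Conditions: Me2SO4 (1.5 equiv), K2CO3, acetone, 50 °C; aq. NH3 quench
Reagents that add atoms: dimethyl sulfate, COS(=O)(=O)OC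
Why: O-alkylation of the vinylogous acid; 4-hydroxy-2-pyrones are methylated mainly at O4 under these conditions, and any 2-methoxy-4-pyranone isomer is separable.

Step 8
Reactants: 13 methyl 4-methoxy-2-oxo-6-({2-[11-(TBSO)undecyl]-1,3-dioxolan-2-yl}methyl)-2H-pyran-5-carboxylate; 14 1,1-dimethoxyethene
Product: 17 methyl 2,4-dimethoxy-6-({2-[11-(TBSO)undecyl]-1,3-dioxolan-2-yl}methyl)benzoate, via bicyclic lactone 15 (not isolated), via trimethoxycyclohexadiene 16 (not isolated)
Conditions: 14 (8 equiv), Et3N (5 mol %), PhMe, base-washed sealed tube, 140 °C
Reagents that add atoms: none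
Why: The electron-rich alkene 14 and the ester-activated pyrone 13 combine in a [4+2] cycloaddition of inverse electron demand: the unsubstituted terminus of 14 bonds to pyrone C6, the position made electrophilic by conjugation with both the 5-ester and the ring carbonyl, while its dimethoxy-bearing carbon bonds to pyrone C3, whether the two bonds form together or stepwise through a dipolar intermediate, and the adduct is the 2-oxabicyclo[2.2.2]octenone 15. Cycloreversion then expels the lactone bridge of 15 as CO2 to leave cyclohexadiene 16, and 1,2-elimination of methanol from the acetal carbon and the neighbouring CH2 of 16 aromatises the ring to 17. The closest known reaction type is the conversion of ester-bearing 2-pyrones such as alkyl coumalates into methoxybenzoates with 1,1-dialkoxyalkenes. The benzene ring is closed by an intermolecular cycloaddition that forms the C5–C6 and C3–C4 bonds suprafacially on both partners, followed by cycloreversion; no tethered ring closure is involved. The two bridgehead stereocentres of 15 are destroyed on CO2 loss, so facial selectivity does not matter and no stereocentre is set. The step needs regioselectivity, with the new methoxyl para to the ester, and the polarisation of C6 by the ester and the lactone carbonyl secures it. It also needs the dioxolane, silyl ether and ester to stay intact; under neutral aprotic heating they are inert, and the trace of Et3N and the base-washed vessel protect 14 from acid. Because the 4-methoxyl and the 6-substituent lower the diene reactivity, a large excess of 14 and 140 °C in a closed vessel are used.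

Step 9
Reactants: 17 methyl 2,4-dimethoxy-6-({2-[11-(TBSO)undecyl]-1,3-dioxolan-2-yl}methyl)benzoate
Product: 18 methyl 2-hydroxy-6-(13-hydroxy-2-oxotridecyl)-4-methoxybenzoate
Conditions: BCl3 (1 M in CH2Cl2, 4 equiv), CH2Cl2, −78 → 0 °C; MeOH quench; then 2 M aq. HCl/THF, rt
Reagents that add atoms: water, O
Why: BCl3 chelates between the ester carbonyl and the ortho methoxyl, so only the C2 methyl ether is cleaved at low temperature, while the C4 ether, which cannot chelate, should persist. The same Lewis acid opens the dioxolane and cleaves the primary silyl ether, and the aqueous HCl stage completes both. Any 19 formed here converges on the target in step 10.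

Step 10
Reactants: 18 methyl 2-hydroxy-6-(13-hydroxy-2-oxotridecyl)-4-methoxybenzoate
Product: 20 2-hydroxy-6-(13-hydroxy-2-oxotridecyl)-4-methoxybenzoic acid (CNP0165592.0), via isocoumarin 19 (not isolated)
Conditions: KOH (1 M aq., 5 equiv), 1,4-dioxane, degassed, 40 °C; then 1 M HCl to pH 3, 0 °C, extraction and concentration without heating
Reagents that add atoms: KOH (its hydroxide oxygen ends in the carboxyl group), [K+].[OH-]
Why: In aqueous base the doubly activated C1' methylene enolises and the enolate oxygen acylates on the neighbouring ester in a six-membered transition state to give enol lactone 19, which hydroxide opens to the keto carboxylate. This neighbouring-group path avoids slow direct saponification of a 2,6-disubstituted salicylate. A non-alcoholic cosolvent prevents re-esterification, and cold acidification limits relactonisation and decarboxylation.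

## Compound list

1 | 12-hydroxydodecanoic acid | OCCCCCCCCCCCC(=O)O | starting material
2 | tert-butyldimethylsilyl 12-[(tert-butyldimethylsilyl)oxy]dodecanoate | CC(C)(C)[Si](C)(C)OCCCCCCCCCCCC(=O)O[Si](C)(C)C(C)(C)C | intermediate
3 | 12-[(tert-butyldimethylsilyl)oxy]dodecanoic acid | CC(C)(C)[Si](C)(C)OCCCCCCCCCCCC(=O)O | intermediate
4 | Meldrum's acid (2,2-dimethyl-1,3-dioxane-4,6-dione) | CC1(C)OC(=O)CC(=O)O1 | starting material
5 | 5-{12-[(tert-butyldimethylsilyl)oxy]-1-hydroxydodecylidene}-2,2-dimethyl-1,3-dioxane-4,6-dione | CC1(C)OC(=O)C(=C(O)CCCCCCCCCCCO[Si](C)(C)C(C)(C)C)C(=O)O1 | intermediate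
6 | methyl 14-[(tert-butyldimethylsilyl)oxy]-3-oxotetradecanoate | COC(=O)CC(=O)CCCCCCCCCCCO[Si](C)(C)C(C)(C)C | intermediate
7 | methyl 2-{2-[11-(TBSO)undecyl]-1,3-dioxolan-2-yl}acetate | COC(=O)CC1(OCCO1)CCCCCCCCCCCO[Si](C)(C)C(C)(C)C | intermediate
8 | 2-{2-[11-(TBSO)undecyl]-1,3-dioxolan-2-yl}acetic acid | OC(=O)CC1(OCCO1)CCCCCCCCCCCO[Si](C)(C)C(C)(C)C | intermediate
9 | dimethyl 3-oxopentanedioate (dimethyl 1,3-acetonedicarboxylate) | COC(=O)CC(=O)CC(=O)OC | starting material
10 | 2-{2-[11-(TBSO)undecyl]-1,3-dioxolan-2-yl}acetyl chloride | ClC(=O)CC1(OCCO1)CCCCCCCCCCCO[Si](C)(C)C(C)(C)C | intermediate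
11 | dimethyl 2-({2-[11-(TBSO)undecyl]-1,3-dioxolan-2-yl}acetyl)-3-oxopentanedioate | COC(=O)CC(=O)C(C(=O)OC)C(=O)CC1(OCCO1)CCCCCCCCCCCO[Si](C)(C)C(C)(C)C | intermediate
12 | methyl 4-hydroxy-2-oxo-6-({2-[11-(TBSO)undecyl]-1,3-dioxolan-2-yl}methyl)-2H-pyran-5-carboxylate | COC(=O)C1=C(CC2(OCCO2)CCCCCCCCCCCO[Si](C)(C)C(C)(C)C)OC(=O)C=C1O | intermediate
13 | methyl 4-methoxy-2-oxo-6-({2-[11-(TBSO)undecyl]-1,3-dioxolan-2-yl}methyl)-2H-pyran-5-carboxylate | COC(=O)C1=C(CC2(OCCO2)CCCCCCCCCCCO[Si](C)(C)C(C)(C)C)OC(=O)C=C1OC | intermediate
14 | 1,1-dimethoxyethene | C=C(OC)OC | starting material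
15 | methyl 5,8,8-trimethoxy-3-oxo-1-({2-[11-(TBSO)undecyl]-1,3-dioxolan-2-yl}methyl)-2-oxabicyclo[2.2.2]oct-5-ene-6-carboxylate (racemic; relative configuration fixed by the bridge) | O=C1OC2(CC3(OCCO3)CCCCCCCCCCCO[Si](C)(C)C(C)(C)C)C(C(=O)OC)=C(OC)C1C(OC)(OC)C2 | intermediate
16 | methyl 4,4,6-trimethoxy-2-({2-[11-(TBSO)undecyl]-1,3-dioxolan-2-yl}methyl)cyclohexa-1,5-diene-1-carboxylate | COC(=O)C1=C(CC2(OCCO2)CCCCCCCCCCCO[Si](C)(C)C(C)(C)C)CC(OC)(OC)C=C1OC | intermediate
17 | methyl 2,4-dimethoxy-6-({2-[11-(TBSO)undecyl]-1,3-dioxolan-2-yl}methyl)benzoate | COC(=O)c1c(OC)cc(OC)cc1CC2(OCCO2)CCCCCCCCCCCO[Si](C)(C)C(C)(C)C | intermediate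
18 | methyl 2-hydroxy-6-(13-hydroxy-2-oxotridecyl)-4-methoxybenzoate | COC(=O)c1c(O)cc(OC)cc1CC(=O)CCCCCCCCCCCO | intermediate
19 | 8-hydroxy-3-(11-hydroxyundecyl)-6-methoxy-1H-isochromen-1-one | COc1cc(O)c2C(=O)OC(CCCCCCCCCCCO)=Cc2c1 | intermediate
20 | 2-hydroxy-6-(13-hydroxy-2-oxotridecyl)-4-methoxybenzoic acid | COc1cc(O)c(C(=O)O)c(CC(=O)CCCCCCCCCCCO)c1 | target

## Step count and least certain steps

Total: 10 steps. Longest linear sequence: 10 steps, from 1 to 20; compounds 4, 9 and 14 are purchased and enter along this line.

**Step 8 (key step).** The most likely failure is a cycloaddition that is too slow. The diene is electron-rich at C4 and hindered at C6, the site of first bond formation, so 14 may oligomerise or be consumed by traces of acid before it adds. Fallback: ring construction by cycloaddition is abandoned and the chain is attached to a preformed arene. The fallback sets out from 3, which is converted with N,O-dimethylhydroxylamine hydrochloride, EDC·HCl and Et3N into N-methoxy-N-methyl-12-[(tert-butyldimethylsilyl)oxy]dodecanamide F1. Purchased methyl 2,4-dimethoxy-6-methylbenzoate F2 is deprotonated at its benzylic methyl group with LiN(iPr)2 (2.2 equiv) in THF at −78 °C and acylated with F1, which should give methyl 2,4-dimethoxy-6-{13-[(tert-butyldimethylsilyl)oxy]-2-oxotridecyl}benzoate F3. Treatment of F3 with BCl3 as in step 9 cleaves the ortho methyl ether and the silyl ether, and the route is rejoined at 18.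

**Step 5.** The acid chloride may be lost through ketene formation with beta-elimination that opens the dioxolane. Acylation may also occur on oxygen instead of carbon, or a second acylation may occur at the other methylene of 9. Fallback: the side chain is built onto a preformed pyrone, so no ketal-bearing acyl donor is needed. The fallback sets out from 9, which is acylated with acetyl chloride under the same MgCl2/pyridine conditions to dimethyl 2-acetyl-3-oxopentanedioate F4. F4 is cyclised with DBU to methyl 4-hydroxy-6-methyl-2-oxo-2H-pyran-5-carboxylate F5, which is methylated with Me2SO4 and K2CO3 to methyl 4-methoxy-6-methyl-2-oxo-2H-pyran-5-carboxylate F6. The 6-methyl group of F6 is deprotonated with LiN(SiMe3)2 (2.1 equiv) in THF at −78 °C and acylated with the amide F1 of the preceding fallback, which should give methyl 4-methoxy-2-oxo-6-{13-[(tert-butyldimethylsilyl)oxy]-2-oxotridecyl}-2H-pyran-5-carboxylate F7. Silyl-transfer ketalisation of F7 as in step 3 returns to the route at 13.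

**Step 9.** Ether cleavage may be unselective, with loss of the C4 methyl group as well. Dioxolane opening by the Lewis acid may also be incomplete or messy and leave chlorinated ether by-products. Fallback: the C2 oxygen is carried as a benzyl ether, so no demethylation is needed. The fallback sets out from 12, which is alkylated with benzyl bromide and K2CO3 to methyl 4-(benzyloxy)-2-oxo-6-({2-[11-(TBSO)undecyl]-1,3-dioxolan-2-yl}methyl)-2H-pyran-5-carboxylate F8. Cycloaddition of F8 with 14 as in step 8 should give methyl 2-(benzyloxy)-4-methoxy-6-({2-[11-(TBSO)undecyl]-1,3-dioxolan-2-yl}methyl)benzoate F9. Hydrogenolysis of F9 (H2, Pd/C, EtOAc) should give methyl 2-hydroxy-4-methoxy-6-({2-[11-(TBSO)undecyl]-1,3-dioxolan-2-yl}methyl)benzoate F10, the same structure as A10. Treatment of F10 with 2 M aq. HCl in THF removes the dioxolane and silyl ether and returns to the route at 18.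

**Step 10.** Three processes may interfere: Claisen-type closure of the C3' enolate onto the ester to a naphthalenediol while the ester and ketone enolate coexist in base; relactonisation on acidification; and decarboxylation of the electron-rich acid on acidification. Fallback: ester cleavage is separated from the basic stage. The fallback sets out from 18, which is lactonised under acid (TsOH cat., PhMe, 80 °C, removal of methanol) to isolated 19. Compound 19 is then opened with LiOH in THF/H2O at 0 °C for a short time and acidified cold to pH 3–4, reaching 20. No compound outside the compound list is made.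

## Further compounds

F1 | step 8 | N-methoxy-N-methyl-12-[(tert-butyldimethylsilyl)oxy]dodecanamide | CON(C)C(=O)CCCCCCCCCCCO[Si](C)(C)C(C)(C)C
F2 | step 8 | methyl 2,4-dimethoxy-6-methylbenzoate (purchased) | COC(=O)c1c(C)cc(OC)cc1OC
F3 | step 8 | methyl 2,4-dimethoxy-6-{13-[(tert-butyldimethylsilyl)oxy]-2-oxotridecyl}benzoate | COC(=O)c1c(OC)cc(OC)cc1CC(=O)CCCCCCCCCCCO[Si](C)(C)C(C)(C)C
F4 | step 5 | dimethyl 2-acetyl-3-oxopentanedioate | COC(=O)CC(=O)C(C(C)=O)C(=O)OC
F5 | step 5 | methyl 4-hydroxy-6-methyl-2-oxo-2H-pyran-5-carboxylate | COC(=O)C1=C(C)OC(=O)C=C1O
F6 | step 5 | methyl 4-methoxy-6-methyl-2-oxo-2H-pyran-5-carboxylate | COC(=O)C1=C(C)OC(=O)C=C1OC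
F7 | step 5 | methyl 4-methoxy-2-oxo-6-{13-[(tert-butyldimethylsilyl)oxy]-2-oxotridecyl}-2H-pyran-5-carboxylate | COC(=O)C1=C(CC(=O)CCCCCCCCCCCO[Si](C)(C)C(C)(C)C)OC(=O)C=C1OC
F8 | step 9 | methyl 4-(benzyloxy)-2-oxo-6-({2-[11-(TBSO)undecyl]-1,3-dioxolan-2-yl}methyl)-2H-pyran-5-carboxylate | COC(=O)C1=C(CC2(OCCO2)CCCCCCCCCCCO[Si](C)(C)C(C)(C)C)OC(=O)C=C1OCc1ccccc1
F9 | step 9 | methyl 2-(benzyloxy)-4-methoxy-6-({2-[11-(TBSO)undecyl]-1,3-dioxolan-2-yl}methyl)benzoate | COC(=O)c1c(OCc2ccccc2)cc(OC)cc1CC3(OCCO3)CCCCCCCCCCCO[Si](C)(C)C(C)(C)C
F10 | step 9 | methyl 2-hydroxy-4-methoxy-6-({2-[11-(TBSO)undecyl]-1,3-dioxolan-2-yl}methyl)benzoate | COC(=O)c1c(O)cc(OC)cc1CC2(OCCO2)CCCCCCCCCCCO[Si](C)(C)C(C)(C)C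
F0 | step 10 | none | none
A1 | alternative 1 | 2-hydroxy-4-methoxybenzoic acid | COc1ccc(C(=O)O)c(O)c1
A2 | alternative 1 | 13-[(tert-butyldimethylsilyl)oxy]-1-[dimethyl(oxo)-λ6-sulfanylidene]tridecan-2-one | CS(C)(=O)=CC(=O)CCCCCCCCCCCO[Si](C)(C)C(C)(C)C
A3 | alternative 1 | 8-hydroxy-6-methoxy-3-{11-[(tert-butyldimethylsilyl)oxy]undecyl}-1H-isochromen-1-one | COc1cc(O)c2C(=O)OC(CCCCCCCCCCCO[Si](C)(C)C(C)(C)C)=Cc2c1
A4 | alternative 2 | 2,2-dimethyl-6-(2,4-dioxo-5-{2-[11-(TBSO)undecyl]-1,3-dioxolan-2-yl}pentyl)-4H-1,3-dioxin-4-one | CC1(C)OC(=O)C=C(CC(=O)CC(=O)CC2(OCCO2)CCCCCCCCCCCO[Si](C)(C)C(C)(C)C)O1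
A5 | alternative 2 | 7-hydroxy-2,2-dimethyl-5-({2-[11-(TBSO)undecyl]-1,3-dioxolan-2-yl}methyl)-4H-1,3-benzodioxin-4-one | CC1(C)OC(=O)c2c(CC3(OCCO3)CCCCCCCCCCCO[Si](C)(C)C(C)(C)C)cc(O)cc2O1
A6 | alternative 3 | methyl 5-chloro-5-oxo-3-({2-[11-(TBSO)undecyl]-1,3-dioxolan-2-yl}methyl)pent-2-enoate (either double-bond isomer) | COC(=O)C=C(CC(Cl)=O)CC1(OCCO1)CCCCCCCCCCCO[Si](C)(C)C(C)(C)C
A7 | alternative 3 | methyl 5-oxo-3-({2-[11-(TBSO)undecyl]-1,3-dioxolan-2-yl}methyl)penta-2,4-dienoate (vinylketene; either double-bond isomer) | COC(=O)C=C(C=C=O)CC1(OCCO1)CCCCCCCCCCCO[Si](C)(C)C(C)(C)C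
A8 | alternative 3 | methoxyacetylene (methoxyethyne) | COC#C
A9 | alternative 3 | methyl 3-(2-methoxy-4-oxocyclobut-2-en-1-yl)-4-{2-[11-(TBSO)undecyl]-1,3-dioxolan-2-yl}but-2-enoate (racemic) | COC(=O)C=C(C1C(=O)C=C1OC)CC2(OCCO2)CCCCCCCCCCCO[Si](C)(C)C(C)(C)C
A10 | alternative 3 | methyl 2-hydroxy-4-methoxy-6-({2-[11-(TBSO)undecyl]-1,3-dioxolan-2-yl}methyl)benzoate | COC(=O)c1c(O)cc(OC)cc1CC2(OCCO2)CCCCCCCCCCCO[Si](C)(C)C(C)(C)C
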